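Ring B (C5–C10, eremophilane numbering) is closed last onto ring A by a Carroll–aldol cascade. The saturated C1–C2 edge of ring A is treated as a former allyl unit C2–C1=C10: a 2α-allylic β-keto ester (from an allylic alcohol and a lactate-derived dioxinone) hands its α-carbon C9 to C10 by [3,3] shift on the α face, loses the tether as CO2, and the released C8 ketone condenses through C7 with the neopentyl C6 aldehyde on quaternary C5 (C6=C7). Thus C9–C10 and C6=C7 arise in one flask, and the cis ring fusion is relayed from a catalytic Diels–Alder step that sets C3, C4, C5 and the sulfur-bearing C10.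

Key step: step 8

Remark: eremophilane numbering is used for all ring compounds (ring A = C1–C5, C10; ring B = C5–C10; C6 = formyl or enone CH on C5; C14 = methyl on C5; C15 = ester carbon on C4; C11–C13 = propanoate side chain); α is the face opposite to C14.
Assumption: the enantiomer of the oxazaborolidinium catalyst named in step 4 is the one that gives 7 as drawn; its antipode would be used if the facial sense proved opposite.

Step 1
Reactants: 1 allyl phenyl sulfide; 2 (E)-crotonaldehyde
Product: 3 (E)-4-(phenylsulfanyl)but-2-enal
Conditions: 2nd-generation Ru isopropoxybenzylidene NHC catalyst (2.5 mol %), 2 (4 equiv), CH2Cl2, 40 °C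
Reagents that add atoms: none
Why: Olefin cross-metathesis between the allyl sulfide and an excess of the enal should give the conjugated (E)-enal with loss of propene; no stereocentre is formed.

Step 2
Reactants: 3 (E)-4-(phenylsulfanyl)but-2-enal
Product: 4 (1E,3E)-4-(phenylsulfanyl)buta-1,3-dien-1-yl acetate
Conditions: Ac2O, Et3N, DMAP (cat.), PhMe, 80 °C
Reagents that add atoms: acetic anhydride CC(=O)OC(C)=O
Why: Vinylogous enolisation at the sulfur-activated γ-CH2 and O-acetylation (dienol acetate formation) should give the 1-acetoxy-4-thio diene, whose (1E,3E) isomer is the one able to react in the cycloaddition.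

Step 3
Reactants: 5 methyl 3-methylbut-2-enoate
Product: 6 methyl (E)-3-methyl-4-oxobut-2-enoate
Conditions: SeO2 (1.1 equiv), 1,4-dioxane, 100 °C
Reagents that add atoms: selenium dioxide O=[Se]=O
Why: Riley allylic oxidation (ene reaction, then [2,3] shift) should oxidise the methyl group trans to the ester and give the (E)-formyl enoate; no stereocentre is formed.

Step 4
Reactants: 4 (1E,3E)-4-(phenylsulfanyl)buta-1,3-dien-1-yl acetate; 6 methyl (E)-3-methyl-4-oxobut-2-enoate
Product: 7 endo cycloadduct (3α-OAc 10α-SPh 5α-CHO 4β-CO2Me ring-A aldehyde)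
Conditions: (S)-o-tolyl-oxazaborolidinium triflimide (diphenylprolinol-derived, 15 mol %), CH2Cl2, −78 → −40 °C
Reagents that add atoms: none
Why: In this Lewis-acid-catalysed Diels–Alder reaction sulfur should steer the regiochemistry (S-bearing terminus to the formyl-bearing carbon), the catalyst-bound formyl group should react endo (SPh, OAc and CHO cis) while the E-alkene keeps CO2Me trans to CHO, and the chiral catalyst should shield one enal face, so that C3, C4, C5 and C10 are set at once.

Step 5
Reactants: 7 endo cycloadduct
Product: 10 2α-hydroxy Δ1(10) ring-A aldehyde (allylic alcohol), via allylic sulfoxide 8 (not isolated), via sulfenate ester 9 (not isolated)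
Conditions: mCPBA (1.0 equiv), CH2Cl2, −78 °C; then P(OMe)3, MeOH, 0 °C → rt
Reagents that add atoms: mCPBA OOC(=O)c1cccc(Cl)c1
Why: Sulfide oxidation followed by the Mislow–Evans [2,3] sulfoxide–sulfenate rearrangement and thiophilic cleavage should transpose the heteroatom suprafacially, so the new C2 carbinol is α (cis to CHO) and the alkene moves to C1=C10, under neutral conditions that should not let the 3-acetate migrate.

Step 6
Reactants: 11 methyl (S)-lactate
Product: 12 methyl (S)-2-(trifluoromethylsulfonyloxy)propanoate
Conditions: Tf2O, 2,6-lutidine, CH2Cl2, −78 → 0 °C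
Reagents that add atoms: triflic anhydride O=S(=O)(OS(=O)(=O)C(F)(F)F)C(F)(F)F
Why: O-Sulfonylation of the chiral-pool hydroxy ester proceeds with retention and turns the lactate carbon into an SN2 electrophile.

Step 7
Reactants: 13 2,2,6-trimethyl-4H-1,3-dioxin-4-one; 12 methyl (S)-2-(trifluoromethylsulfonyloxy)propanoate
Product: 15 dioxinone side-chain reagent, via lithium dienolate 14 (not isolated)
Conditions: LDA (1.0 equiv), THF, −78 °C; then 12, DMPU, −78 → −30 °C
Reagents that add atoms: none
Why: γ-Alkylation of the dioxinone dienolate by SN2 displacement of the α-triflyloxy ester with inversion should set the (S)-configured C11 from (S)-lactate.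

Step 8
Reactants: 10 2α-hydroxy Δ1(10) ring-A aldehyde; 15 dioxinone side-chain reagent
Product: 20 cis-fused 3α-acetoxy-1,6-dien-8-one, via acylketene 16 (not isolated), via allylic β-keto ester 17 (not isolated), via β-keto acid 18 (not isolated), via keto aldehyde 19 (not isolated)
Conditions: o-dichlorobenzene, 120 °C then 175 °C; cool, pyrrolidine/AcOH (30 mol %), 60 °C; one pot
Reagents that add atoms: none
Why: Heating converts 15 by retro-[4+2] loss of acetone into acylketene 16, which O-acylates the 2α-hydroxyl of 10; the enol of the resulting allylic β-keto ester 17 then undergoes the Carroll (decarboxylative Claisen) [3,3] shift through a boat-like six-membered transition state, forming C9–C10 and moving the alkene to C1=C2, and β-keto acid 18 loses CO2 to give keto aldehyde 19. Amine catalysis then effects the intramolecular aldol condensation of C7 onto the C6 aldehyde, the second half of a Robinson-type annulation, which closes ring B in a 6-(enolendo)-exo-trig mode and creates C6=C7. The closest known reaction types are the thermal Carroll rearrangement of allylic acetoacetates and the amine-catalysed aldol cyclodehydration of 1,5-keto aldehydes. The only new stereocentre, C10, is controlled by the C2 carbinol through suprafacial 1,3-chirality transfer (α-oxygen to α-carbon), which places C9 cis to the formyl group on C5 and hence gives the cis ring fusion. Regioselectivity is secured by the tether, which can deliver C9 only to C10 although it adjoins quaternary C5, and by ring size, since after the shift only C7 (not C9) can reach C6 in a six-membered ring. The chemoselectivity needed is acylation of the allylic hydroxyl next to a non-enolisable aldehyde, and the neutral medium should protect the 3-acetate and the C11 ester stereocentre.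

Step 9
Reactants: 20 cis-fused 3α-acetoxy-1,6-dien-8-one
Product: 21 3α-acetoxy-6-en-8-one
Conditions: H2 (1 atm), RhCl(PPh3)3 (5 mol %), PhH/EtOH, rt
Reagents that add atoms: none
Why: Homogeneous Rh-catalysed hydrogenation should reduce the cis-disubstituted C1=C2 alkene and leave the trisubstituted conjugated C6=C7 enone and the acetate untouched; no stereocentre is formed.

Step 10
Reactants: 21 3α-acetoxy-6-en-8-one
Product: 22 3α-alcohol
Conditions: HCl (0.5 M in MeOH), 0 °C → rt
Reagents that add atoms: none
Why: Acid-catalysed transesterification (methanolysis) should remove the secondary acetate without the E1cB elimination or C11 epimerisation that base could cause in this β-acyloxy ester; the methyl esters exchange degenerately.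

Step 11
Reactants: 22 3α-alcohol; 23 angelic acid
Product: 24 CNP0265265.1
Conditions: PPh3, diisopropyl azodicarboxylate, PhMe, 0 °C → rt
Reagents that add atoms: none
Why: In this Mitsunobu esterification the activated 3α-oxygen is displaced by angelate in an SN2 step with inversion, which installs the ester and corrects C3 to β under neutral conditions that should not isomerise the (Z)-2-methylbut-2-enoate; anti elimination toward C4 is blocked because H-4 is cis to the leaving group.

Compound list
1 | allyl phenyl sulfide | C=CCSc1ccccc1 | starting material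
2 | (E)-but-2-enal (crotonaldehyde) | C/C=C/C=O | starting material
3 | (E)-4-(phenylsulfanyl)but-2-enal | O=C/C=C/CSc1ccccc1 | intermediate
4 | (1E,3E)-4-(phenylsulfanyl)buta-1,3-dien-1-yl acetate | CC(=O)O/C=C/C=C/Sc1ccccc1 | intermediate
5 | methyl 3-methylbut-2-enoate | COC(=O)C=C(C)C | starting material
6 | methyl (E)-3-methyl-4-oxobut-2-enoate | COC(=O)/C=C(\C)C=O | intermediate
7 | methyl 6-acetoxy-2-formyl-2-methyl-3-(phenylsulfanyl)cyclohex-4-ene-1-carboxylate; 3α-OAc, 10α-SPh, 5α-CHO, 5β-Me, 4β-CO2Me, Δ1 | CC(=O)O[C@H]1C=C[C@@H](Sc2ccccc2)[C@@](C)(C=O)[C@@H]1C(=O)OC | intermediate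
8 | allylic sulfoxide of 7 (10α-S(O)Ph, both sulfur epimers) | CC(=O)O[C@H]1C=C[C@@H](S(=O)c2ccccc2)[C@@](C)(C=O)[C@@H]1C(=O)OC | intermediate
9 | sulfenate ester (2α-OSPh, Δ1(10)) | CC(=O)O[C@H]1[C@@H](OSc2ccccc2)C=C[C@@](C)(C=O)[C@@H]1C(=O)OC | intermediate
10 | methyl 6-acetoxy-2-formyl-5-hydroxy-2-methylcyclohex-3-ene-1-carboxylate; 2α-OH, 3α-OAc, 5α-CHO, 5β-Me, 4β-CO2Me, Δ1(10) | CC(=O)O[C@H]1[C@@H](O)C=C[C@@](C)(C=O)[C@@H]1C(=O)OC | intermediate
11 | methyl (S)-lactate | C[C@H](O)C(=O)OC | starting material
12 | methyl (S)-2-(trifluoromethylsulfonyloxy)propanoate | C[C@H](OS(=O)(=O)C(F)(F)F)C(=O)OC | intermediate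
13 | 2,2,6-trimethyl-4H-1,3-dioxin-4-one | CC1=CC(=O)OC(C)(C)O1 | starting material
14 | lithium dienolate of 13 | C=C1C=C([O-])OC(C)(C)O1.[Li+] | intermediate
15 | methyl (2S)-3-(2,2-dimethyl-4-oxo-4H-1,3-dioxin-6-yl)-2-methylpropanoate | COC(=O)[C@@H](C)CC1=CC(=O)OC(C)(C)O1 | intermediate
16 | acylketene, methyl (2S)-2-methyl-4,6-dioxohex-5-enoate | COC(=O)[C@@H](C)CC(=O)C=C=O | intermediate
17 | allylic β-keto ester: 2α-O-[(5S)-6-methoxy-5-methyl-3,6-dioxohexanoyl] derivative of 10 | CC(=O)O[C@H]1[C@@H](OC(=O)CC(=O)C[C@H](C)C(=O)OC)C=C[C@@](C)(C=O)[C@@H]1C(=O)OC | intermediate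
18 | β-keto acid from the [3,3] shift (C9 carboxylic acid, C9 configuration undefined, 10α side chain, Δ1) | CC(=O)O[C@H]1C=C[C@@H](C(C(=O)O)C(=O)C[C@H](C)C(=O)OC)[C@@](C)(C=O)[C@@H]1C(=O)OC | intermediate
19 | keto aldehyde: methyl 6-acetoxy-2-formyl-2-methyl-3-[(4S)-5-methoxy-4-methyl-2,5-dioxopentyl]cyclohex-4-ene-1-carboxylate (10α side chain, 5α-CHO) | CC(=O)O[C@H]1C=C[C@@H](CC(=O)C[C@H](C)C(=O)OC)[C@@](C)(C=O)[C@@H]1C(=O)OC | intermediate
20 | dimethyl 3α-acetoxy-8-oxo-10βH-eremophila-1,6-diene-12,15-dioate (11S, cis-fused) | CC(=O)O[C@H]1C=C[C@H]2CC(=O)C([C@H](C)C(=O)OC)=C[C@@]2(C)[C@@H]1C(=O)OC | intermediate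
21 | dimethyl 3α-acetoxy-8-oxo-10βH-eremophil-6-ene-12,15-dioate (11S) | CC(=O)O[C@H]1CC[C@H]2CC(=O)C([C@H](C)C(=O)OC)=C[C@@]2(C)[C@@H]1C(=O)OC | intermediate
22 | dimethyl 3α-hydroxy-8-oxo-10βH-eremophil-6-ene-12,15-dioate (11S) | O[C@H]1CC[C@H]2CC(=O)C([C@H](C)C(=O)OC)=C[C@@]2(C)[C@@H]1C(=O)OC | intermediate
23 | angelic acid, (Z)-2-methylbut-2-enoic acid | C/C=C(/C)C(=O)O | starting material
24 | CNP0265265.1, dimethyl 3β-angeloyloxy-8-oxo-10βH-eremophil-6-ene-12,15-dioate (11S) | C/C=C(/C)C(=O)O[C@@H]1CC[C@H]2CC(=O)C([C@H](C)C(=O)OC)=C[C@@]2(C)[C@@H]1C(=O)OC | target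

Total step count: 11. Longest linear sequence: 8 steps (steps 1, 2, 4, 5, 8, 9, 10, 11).

Steps most likely to fail

Step 8. The [3,3] shift has to form a bond at a ring carbon next to a quaternary centre and needs about 175 °C. Before it occurs, the acylketene may acylate the bridged lactol tautomer of 10 instead of the allylic hydroxyl, and the 3-acetate may be lost or migrate thermally before the aldol closure. The fallback sets out from 10 and 15, which are heated only to 110 °C so that the allylic β-keto ester 17 can be isolated. Ester 17 is then treated with Pd(PPh3)4 in THF at room temperature. Ionisation to a π-allylpalladium/β-keto carboxylate ion pair, loss of CO2 and recombination (Pd-catalysed decarboxylative allylic alkylation) replace the pericyclic step. The 3-acetoxy group should disfavour attack at the adjacent C2 terminus, and double inversion keeps C9 on the α face, so keto aldehyde 19 should result. Pyrrolidinium acetate then closes 19 to 20, where the route is rejoined. This fallback makes no compound outside the list (F0).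

Step 4. Endo or facial selectivity may be insufficient with a trisubstituted, doubly activated enal, and the thioether of the diene may inhibit the boron catalyst. The fallback sets out from 4 and 6 and gives up catalyst control: an endo-selective cycloaddition under Me2AlCl catalysis (CH2Cl2, −78 °C) would give 7 as a racemate, that is together with the enantiomer of the cycloadduct F1. The two are separated by preparative chromatography on a chiral stationary phase, and the route is rejoined at 7.

Step 11. The SN2 displacement at the hindered C3 carbinol, flanked by the C4 ester, may be slow, which opens the way to elimination toward C2, to substitution with retention, or to partial isomerisation of the angelate to the tiglate. The fallback sets out from 22 and replaces inversion by an oxidation–reduction sequence. Oxidation with Dess–Martin periodinane gives the 3-ketone F2, a β-keto ester. Chelation-controlled reduction with Zn(BH4)2 (Et2O, −20 °C), with hydride delivered to the zinc chelate from the α face and the saturated ketone reduced in preference to the enone, gives the 3β-alcohol F3. Acylation of F3 with angelic 2,4,6-trichlorobenzoic anhydride F4 (made from 23, 2,4,6-trichlorobenzoyl chloride and Et3N; PhMe, 80 °C, no DMAP) then gives 24.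

Further compounds
F0 | step 8 | none | none
F1 | step 4 | enantiomer of cycloadduct 7 | CC(=O)O[C@@H]1C=C[C@H](Sc2ccccc2)[C@](C)(C=O)[C@H]1C(=O)OC
F2 | step 11 | 3-ketone, dimethyl 3,8-dioxo-10βH-eremophil-6-ene-12,15-dioate | O=C1CC[C@H]2CC(=O)C([C@H](C)C(=O)OC)=C[C@@]2(C)[C@@H]1C(=O)OC
F3 | step 11 | 3β-alcohol, C3 epimer of 22 | O[C@@H]1CC[C@H]2CC(=O)C([C@H](C)C(=O)OC)=C[C@@]2(C)[C@@H]1C(=O)OC
F4 | step 11 | angelic 2,4,6-trichlorobenzoic anhydride | C/C=C(/C)C(=O)OC(=O)c1c(Cl)cc(Cl)cc1Cl
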